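The vinylogous ester O1–C8a=C4a–C4=O joins the tetrol carbocycle (C4a, C5, C6, C7, C8, C8a) to the pyranone. The route reads it as the cycloadduct of a cyclic acylketene O=C8a–C4a=C4=O. The ketene is released from a seven-membered 2-diazo-1,3-dione in which C4 still sits in the ring between C4a and C5. One heating expels N2 and moves C5 from C4 to C4a (cycloheptane to cyclohexane, retention at C5). A 2-benzyloxy-1-alkene then delivers C2, C3 and the arylethyl arm, and loss of benzyl alcohol completes the pyranone. The precursor, a tetra-oxygenated diazocycloheptanedione, is made from D-galactose by ring-closing metathesis.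

Key step: step 12

Remark: locants C2 to C8a on intermediates are the chromone locants these atoms carry in the target; 1, 4 and 14 are taken as purchasable.

Step 1
Reactants: 1 methyl 2,3,4-tri-O-benzyl-α-D-galactopyranoside
Product: 2 methyl 2,3,4-tri-O-benzyl-6-deoxy-6-iodo-α-D-galactopyranoside
Conditions: I2, PPh3, imidazole, toluene, 70 °C
Reagents that add atoms: iodine, [I][I]
Why: Garegg–Samuelsson (Appel-type) iodination replaces the only free, primary hydroxyl and touches no stereocentre.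

Step 2
Reactants: 2 methyl 2,3,4-tri-O-benzyl-6-deoxy-6-iodo-α-D-galactopyranoside
Product: 3 (2R,3S,4S)-2,3,4-tris(benzyloxy)hex-5-enal (2,3,4-tri-O-benzyl-5,6-dideoxy-L-arabino-hex-5-enose)
Conditions: Zn dust, THF/H2O 9:1, ultrasound, 40 °C
Reagents that add atoms: none
Why: Bernet–Vasella reductive fragmentation opens the 6-iodopyranoside to the enal, and galactose C2, C3 and C4 pass unchanged into future C7, C6 and C5.

Step 3
Reactants: 3 (2R,3S,4S)-2,3,4-tris(benzyloxy)hex-5-enal; 4 methoxyallene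
Product: 6 (4S,5S,6S,7S)-5,6,7-tris(benzyloxy)-3-methoxynona-1,2,8-trien-4-ol, via 1-lithio-1-methoxyallene 5 (not isolated)
Conditions: 4, n-BuLi, THF, −78 °C; 3 premixed with MgBr2·OEt2 in CH2Cl2, −78 °C; H2O quench
Reagents that add atoms: n-butyllithium, [Li]CCCC (its lithium stays in 5 only)
Why: The acryloyl anion equivalent adds to the aldehyde under Cram chelate control, magnesium bridging C=O and the α-benzyloxy oxygen, which should give the syn (threo) carbinol and so set future C8 trans to C7.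

Step 4
Reactants: 6 (4S,5S,6S,7S)-5,6,7-tris(benzyloxy)-3-methoxynona-1,2,8-trien-4-ol
Product: 7 benzyl (4S,5R,6S,7S)-5,6,7-tris(benzyloxy)-3-methoxynona-1,2,8-trien-4-yl carbonate
Conditions: CbzCl, DMAP, pyridine, CH2Cl2, 0 °C to rt
Reagents that add atoms: benzyl chloroformate, O=C(Cl)OCc1ccccc1
Why: O-acylation gives the mixed carbonate with retention at carbon, which marks future C8 with an electron-poor group that hydrogenolysis can remove.

Step 5
Reactants: 7 benzyl (4S,5R,6S,7S)-5,6,7-tris(benzyloxy)-3-methoxynona-1,2,8-trien-4-yl carbonate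
Product: 8 benzyl (4S,5R,6S,7S)-5,6,7-tris(benzyloxy)-3-oxonona-1,8-dien-4-yl carbonate
Conditions: 5% aq H2SO4, THF, 0 °C
Reagents that add atoms: water, O
Why: Acid hydrolysis of the 1-alkoxyallene (protonation at the central carbon, hydration, loss of methanol) unmasks the vinyl ketone under conditions that spare the ethers and the carbonate.

Step 6
Reactants: 8 benzyl (4S,5R,6S,7S)-5,6,7-tris(benzyloxy)-3-oxonona-1,8-dien-4-yl carbonate
Product: 9 benzyl (1S,2R,3S,4S)-2,3,4-tris(benzyloxy)-7-oxocyclohept-5-en-1-yl carbonate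
Conditions: second-generation Hoveyda–Grubbs catalyst (5 mol %), toluene (2 mM), 80 °C
Reagents that add atoms: none
Why: Ring-closing metathesis of the allylic-ether alkene with the vinyl ketone closes the cycloheptenone, a ring size well served by this reaction on sugar-derived dienes, and creates no stereocentre.

Step 7
Reactants: 9 benzyl (1S,2R,3S,4S)-2,3,4-tris(benzyloxy)-7-oxocyclohept-5-en-1-yl carbonate
Product: 11 benzyl (1S,2R,3S,4S)-2,3,4-tris(benzyloxy)-5-hydroxy-7-oxocycloheptyl carbonate (epimeric at the new carbinol), via pinacol boronate 10 (not isolated)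
Conditions: B2pin2, CuCl (5 mol %), Xantphos, NaOt-Bu (10 mol %), MeOH, THF, rt; then NaBO3·4H2O, THF/H2O, rt
Reagents that add atoms: bis(pinacolato)diboron, CC1(C)OB(OC1(C)C)B1OC(C)(C)C(C)(C)O1 (boron unit of 10); sodium perborate, [Na+].[O-]OB=O (oxygen of 11)
Why: Copper-catalysed conjugate borylation followed by C–B oxidation puts oxygen on the β-carbon (future C4), and the new carbinol centre needs no control because step 8 removes it.

Step 8
Reactants: 11 benzyl (1S,2R,3S,4S)-2,3,4-tris(benzyloxy)-5-hydroxy-7-oxocycloheptyl carbonate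
Product: 12 benzyl (1S,2R,3R,4R)-2,3,4-tris(benzyloxy)-5,7-dioxocycloheptyl carbonate
Conditions: Dess–Martin periodinane, CH2Cl2, 0 °C to rt
Reagents that add atoms: none
Why: Dess–Martin oxidation turns the β-hydroxy ketone into the 1,3-diketone without base, so the α-oxygenated centres and the carbonate are not put at risk.

Step 9
Reactants: 12 benzyl (1S,2R,3R,4R)-2,3,4-tris(benzyloxy)-5,7-dioxocycloheptyl carbonate
Product: 13 benzyl (1S,2R,3R,4R)-2,3,4-tris(benzyloxy)-6-diazo-5,7-dioxocycloheptyl carbonate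
Conditions: p-ABSA, Et3N, MeCN, 0 °C
Reagents that add atoms: 4-acetamidobenzenesulfonyl azide, CC(=O)Nc1ccc(cc1)S(=O)(=O)N=[N+]=[N-]
Why: Regitz diazo transfer occurs at the doubly activated methylene (future C4a), whose acidity keeps the mild base away from the flanking stereocentres.

Step 10
Reactants: 14 3-(3-hydroxy-4-methoxyphenyl)propanoic acid
Product: 15 benzyl 3-[3-(benzyloxy)-4-methoxyphenyl]propanoate
Conditions: BnBr (2.5 equiv), K2CO3, DMF, 60 °C
Reagents that add atoms: benzyl bromide, BrCc1ccccc1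
Why: Double O-alkylation (Williamson type) benzylates the phenol and the carboxylate in one operation.

Step 11
Reactants: 15 benzyl 3-[3-(benzyloxy)-4-methoxyphenyl]propanoate
Product: 16 2-(benzyloxy)-4-[3-(benzyloxy)but-3-en-1-yl]-1-methoxybenzene
Conditions: Cp2TiMe2, toluene, 70 °C, dark
Reagents that add atoms: dimethyltitanocene Cp2TiMe2, C[Ti](C)(C1C=CC=C1)C1C=CC=C1
Why: Petasis methylenation of the ester carbonyl gives the terminal 1,1-disubstituted enol ether as a single regioisomer, which ketone enolisation could not guarantee.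

Step 12
Reactants: 13 benzyl (1S,2R,3R,4R)-2,3,4-tris(benzyloxy)-6-diazo-5,7-dioxocycloheptyl carbonate; 16 2-(benzyloxy)-4-[3-(benzyloxy)but-3-en-1-yl]-1-methoxybenzene
Product: 19 benzyl (5S,6S,7R,8S)-5,6,7-tris(benzyloxy)-2-{2-[3-(benzyloxy)-4-methoxyphenyl]ethyl}-4-oxo-5,6,7,8-tetrahydro-4H-chromen-8-yl carbonate, via acylketene 17 (not isolated), via ketal cycloadduct 18 (not isolated)
Conditions: 13, 16 (3 equiv), toluene, 140 °C, sealed tube; cool, p-TsOH·H2O (5 mol %), rt
Reagents that add atoms: none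
Why: Heating expels N2 from 13 while the C4–C5 bond, held antiperiplanar to the C–N2 bond by the ring, moves to C4a (Wolff rearrangement of a cyclic 2-diazo-1,3-diketone), so the cycloheptane contracts to the cyclohexane of acylketene 17 and the migrating C5 keeps its configuration. The 1-oxadiene O=C8a–C4a=C4 of 17 then takes up enol ether 16 in an inverse-demand hetero-Diels–Alder reaction, the established route from acylketenes and enol ethers to 2-alkoxy-2,3-dihydropyran-4-ones and, after loss of the alcohol, to 4-pyranones. The carbocycle is closed by the 1,2-shift (new bond C4a–C5, six ring atoms from seven) and the pyranone by a concerted asynchronous [4+2] closure in which the nucleophilic CH2 of 16 bonds to the ketene carbon C4 (C3–C4) ahead of O1–C2, which fixes the regiochemistry. The only new stereocentre, ketal carbon C2 of 18, needs no control because p-TsOH removes benzyl alcohol across C2–C3; C6, C7 and C8 are bystanders. The one selectivity needed is migration of C5 rather than C8: both bonds are equally aligned, so the choice is electronic, and the benzyl-ether carbon C5 is the more electron-rich migrating group, whereas C8 is deactivated by its carbonate, in line with the rule that acceptor-substituted carbons shift reluctantly in unsymmetrical diazodiketones. Metal-free heating is chosen so that carbenoid dihydrofuran formation with 16 cannot compete.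

Step 13
Reactants: 19 benzyl (5S,6S,7R,8S)-5,6,7-tris(benzyloxy)-2-{2-[3-(benzyloxy)-4-methoxyphenyl]ethyl}-4-oxo-5,6,7,8-tetrahydro-4H-chromen-8-yl carbonate
Product: 20 (5S,6S,7R,8S)-5,6,7,8-tetrahydroxy-2-[2-(3-hydroxy-4-methoxyphenyl)ethyl]-5,6,7,8-tetrahydro-4H-chromen-4-one
Conditions: H2 (1 atm), Pd/C, EtOAc/MeOH, rt
Reagents that add atoms: none
Why: Catalytic hydrogenolysis cleaves the four benzyl ethers and the benzyl carbonate (which then loses CO2) in one neutral operation that leaves all four carbinol centres untouched.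

Compound list
1 | methyl 2,3,4-tri-O-benzyl-α-D-galactopyranoside | CO[C@@H]1[C@H](OCc2ccccc2)[C@@H](OCc2ccccc2)[C@@H](OCc2ccccc2)[C@@H](CO)O1 | starting material
2 | methyl 2,3,4-tri-O-benzyl-6-deoxy-6-iodo-α-D-galactopyranoside | CO[C@@H]1[C@H](OCc2ccccc2)[C@@H](OCc2ccccc2)[C@@H](OCc2ccccc2)[C@@H](C[I])O1 | intermediate
3 | (2R,3S,4S)-2,3,4-tris(benzyloxy)hex-5-enal | O=C[C@H](OCc1ccccc1)[C@@H](OCc1ccccc1)[C@@H](OCc1ccccc1)C=C | intermediate
4 | methoxyallene (1-methoxypropa-1,2-diene) | COC=C=C | starting material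
5 | 1-lithio-1-methoxyallene | [Li]C(OC)=C=C | intermediate
6 | (4S,5S,6S,7S)-5,6,7-tris(benzyloxy)-3-methoxynona-1,2,8-trien-4-ol | C=C=C(OC)[C@@H](O)[C@H](OCc1ccccc1)[C@@H](OCc1ccccc1)[C@@H](OCc1ccccc1)C=C | intermediate
7 | benzyl (4S,5R,6S,7S)-5,6,7-tris(benzyloxy)-3-methoxynona-1,2,8-trien-4-yl carbonate | C=C=C(OC)[C@@H](OC(=O)OCc1ccccc1)[C@H](OCc1ccccc1)[C@@H](OCc1ccccc1)[C@@H](OCc1ccccc1)C=C | intermediate
8 | benzyl (4S,5R,6S,7S)-5,6,7-tris(benzyloxy)-3-oxonona-1,8-dien-4-yl carbonate | C=CC(=O)[C@@H](OC(=O)OCc1ccccc1)[C@H](OCc1ccccc1)[C@@H](OCc1ccccc1)[C@@H](OCc1ccccc1)C=C | intermediate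
9 | benzyl (1S,2R,3S,4S)-2,3,4-tris(benzyloxy)-7-oxocyclohept-5-en-1-yl carbonate | O=C1[C@@H](OC(=O)OCc2ccccc2)[C@H](OCc2ccccc2)[C@@H](OCc2ccccc2)[C@@H](OCc2ccccc2)C=C1 | intermediate
10 | β-(pinacolboryl) ketone from 9 (epimeric at the C–B carbon) | O=C1[C@@H](OC(=O)OCc2ccccc2)[C@H](OCc2ccccc2)[C@@H](OCc2ccccc2)[C@@H](OCc2ccccc2)C(B2OC(C)(C)C(C)(C)O2)C1 | intermediate
11 | benzyl (1S,2R,3S,4S)-2,3,4-tris(benzyloxy)-5-hydroxy-7-oxocycloheptyl carbonate (epimeric at the carbinol) | O=C1[C@@H](OC(=O)OCc2ccccc2)[C@H](OCc2ccccc2)[C@@H](OCc2ccccc2)[C@@H](OCc2ccccc2)C(O)C1 | intermediate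
12 | benzyl (1S,2R,3R,4R)-2,3,4-tris(benzyloxy)-5,7-dioxocycloheptyl carbonate | O=C1[C@@H](OC(=O)OCc2ccccc2)[C@H](OCc2ccccc2)[C@@H](OCc2ccccc2)[C@@H](OCc2ccccc2)C(=O)C1 | intermediate
13 | benzyl (1S,2R,3R,4R)-2,3,4-tris(benzyloxy)-6-diazo-5,7-dioxocycloheptyl carbonate | O=C1[C@@H](OC(=O)OCc2ccccc2)[C@H](OCc2ccccc2)[C@@H](OCc2ccccc2)[C@@H](OCc2ccccc2)C(=O)C1=[N+]=[N-] | intermediate
14 | 3-(3-hydroxy-4-methoxyphenyl)propanoic acid | COc1ccc(CCC(=O)O)cc1O | starting material
15 | benzyl 3-[3-(benzyloxy)-4-methoxyphenyl]propanoate | COc1ccc(CCC(=O)OCc2ccccc2)cc1OCc1ccccc1 | intermediate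
16 | 2-(benzyloxy)-4-[3-(benzyloxy)but-3-en-1-yl]-1-methoxybenzene | COc1ccc(CCC(=C)OCc2ccccc2)cc1OCc1ccccc1 | intermediate
17 | benzyl (1S,2R,3S,4S)-2,3,4-tris(benzyloxy)-6-oxo-5-(oxomethylidene)cyclohexyl carbonate (acylketene) | O=C=C1C(=O)[C@@H](OC(=O)OCc2ccccc2)[C@H](OCc2ccccc2)[C@@H](OCc2ccccc2)[C@H]1OCc1ccccc1 | intermediate
18 | benzyl (5S,6S,7R,8S)-2,5,6,7-tetrakis(benzyloxy)-2-{2-[3-(benzyloxy)-4-methoxyphenyl]ethyl}-4-oxo-3,4,5,6,7,8-hexahydro-2H-chromen-8-yl carbonate (C2 epimers) | COc1ccc(CCC2(OCc3ccccc3)CC(=O)C3=C(O2)[C@@H](OC(=O)OCc2ccccc2)[C@H](OCc2ccccc2)[C@@H](OCc2ccccc2)[C@H]3OCc2ccccc2)cc1OCc1ccccc1 | intermediate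
19 | benzyl (5S,6S,7R,8S)-5,6,7-tris(benzyloxy)-2-{2-[3-(benzyloxy)-4-methoxyphenyl]ethyl}-4-oxo-5,6,7,8-tetrahydro-4H-chromen-8-yl carbonate | COc1ccc(CCc2cc(=O)c3c(o2)[C@@H](OC(=O)OCc2ccccc2)[C@H](OCc2ccccc2)[C@@H](OCc2ccccc2)[C@H]3OCc2ccccc2)cc1OCc1ccccc1 | intermediate
20 | (5S,6S,7R,8S)-5,6,7,8-tetrahydroxy-2-[2-(3-hydroxy-4-methoxyphenyl)ethyl]-5,6,7,8-tetrahydro-4H-chromen-4-one | COc1ccc(CCc2cc(=O)c3c(o2)[C@@H](O)[C@H](O)[C@@H](O)[C@H]3O)cc1O | target

Total step count: 13. Longest linear sequence: 11 (steps 1 to 9, 12 and 13).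

Steps most likely to fail

Step 12. The shift may not discriminate well enough between the two acyl–carbon bonds, so that part of the material contracts with the carbonate-bearing carbon migrating. Ketene dimerisation, or capture of the ketene by prematurely released benzyl alcohol, would add to the loss.

The fallback is a contraction whose direction is fixed by constitution. It sets out from enone 9 and ester 15 and comes back at 19.
- Ester 15 is reduced with i-Bu2AlH to 3-[3-(benzyloxy)-4-methoxyphenyl]propanal F1.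
- F1 is homologated with the Ohira–Bestmann reagent (K2CO3, MeOH) to 4-[3-(benzyloxy)-4-methoxyphenyl]but-1-yne F2.
- Enone 9 is iodinated at its α-carbon (I2, pyridine) to the 2-iodoenone F3.
- F3 is joined to F2 by Sonogashira coupling (PdCl2(PPh3)2, CuI, Et3N) to the 2-alkynylenone F4.
- F4 is epoxidised (t-BuOOH, DBU) to the epoxy ketone F5.
- BF3·OEt2 opens the epoxide at the carbon next to C5, and the ring acyl carbon C8a shifts to that carbon. This is the 1,2-acyl shift of an α,β-epoxy ketone, again cycloheptane to cyclohexane.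
- The resulting 2-alkynoylcyclohexanone F6 closes by 6-endo addition of its enol oxygen to the ynone (Et2NH, then cat. TfOH) to 19.

Step 3. Facial selectivity may be poor if the magnesium chelate is not the reacting species, and the allenyl metal may attack through its γ-carbon.

The fallback corrects the centre instead of controlling it. It sets out from 3 and 4 and comes back at 6.
- Addition of 5 without any magnesium salt, under Felkin–Anh control, should favour the epimeric carbinol (4R,5S,6S,7S)-5,6,7-tris(benzyloxy)-3-methoxynona-1,2,8-trien-4-ol F7.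
- Mitsunobu inversion (4-nitrobenzoic acid, PPh3, DIAD) gives (4S,5R,6S,7S)-5,6,7-tris(benzyloxy)-3-methoxynona-1,2,8-trien-4-yl 4-nitrobenzoate F8.
- Methanolysis (K2CO3, MeOH) returns 6.

Step 13. Over-reduction may occur, by hydrogenolysis of the allylic C5–O or C8–O bond or by saturation of C2=C3 of the pyranone.

The fallback is a non-reductive deprotection. It sets out from 19 and comes back at 20.
- K2CO3 in MeOH at 0 °C cleaves the carbonate to (5S,6S,7S,8S)-5,6,7-tris(benzyloxy)-2-{2-[3-(benzyloxy)-4-methoxyphenyl]ethyl}-8-hydroxy-5,6,7,8-tetrahydro-4H-chromen-4-one F9.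
- BCl3 with pentamethylbenzene in CH2Cl2 at −78 °C then removes the four benzyl groups as scavenged benzyl cations.

Further compounds
F1 | step 12 | 3-[3-(benzyloxy)-4-methoxyphenyl]propanal | COc1ccc(CCC=O)cc1OCc1ccccc1
F2 | step 12 | 4-[3-(benzyloxy)-4-methoxyphenyl]but-1-yne | COc1ccc(CCC#C)cc1OCc1ccccc1
F3 | step 12 | benzyl (1S,2R,3S,4S)-2,3,4-tris(benzyloxy)-6-iodo-7-oxocyclohept-5-en-1-yl carbonate | O=C1[C@@H](OC(=O)OCc2ccccc2)[C@H](OCc2ccccc2)[C@@H](OCc2ccccc2)[C@@H](OCc2ccccc2)C=C1I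
F4 | step 12 | 2-alkynylenone from F3 and F2 | O=C1[C@@H](OC(=O)OCc2ccccc2)[C@H](OCc2ccccc2)[C@@H](OCc2ccccc2)[C@@H](OCc2ccccc2)C=C1C#CCCc1ccc(OC)c(OCc2ccccc2)c1
F5 | step 12 | 2,3-epoxide of F4 (either epoxide face serves) | O=C1[C@@H](OC(=O)OCc2ccccc2)[C@H](OCc2ccccc2)[C@@H](OCc2ccccc2)[C@@H](OCc2ccccc2)C2OC12C#CCCc1ccc(OC)c(OCc2ccccc2)c1
F6 | step 12 | ring-contracted 2-alkynoylcyclohexanone (enolisable at C4a) | O=C(C#CCCc1ccc(OC)c(OCc2ccccc2)c1)C1C(=O)[C@@H](OC(=O)OCc2ccccc2)[C@H](OCc2ccccc2)[C@@H](OCc2ccccc2)[C@H]1OCc1ccccc1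
F7 | step 3 | (4R,5S,6S,7S)-5,6,7-tris(benzyloxy)-3-methoxynona-1,2,8-trien-4-ol | C=C=C(OC)[C@H](O)[C@H](OCc1ccccc1)[C@@H](OCc1ccccc1)[C@@H](OCc1ccccc1)C=C
F8 | step 3 | (4S,5R,6S,7S)-5,6,7-tris(benzyloxy)-3-methoxynona-1,2,8-trien-4-yl 4-nitrobenzoate | C=C=C(OC)[C@@H](OC(=O)c1ccc(cc1)[N+](=O)[O-])[C@H](OCc1ccccc1)[C@@H](OCc1ccccc1)[C@@H](OCc1ccccc1)C=C
F9 | step 13 | (5S,6S,7S,8S)-5,6,7-tris(benzyloxy)-2-{2-[3-(benzyloxy)-4-methoxyphenyl]ethyl}-8-hydroxy-5,6,7,8-tetrahydro-4H-chromen-4-one | COc1ccc(CCc2cc(=O)c3c(o2)[C@@H](O)[C@H](OCc2ccccc2)[C@@H](OCc2ccccc2)[C@H]3OCc2ccccc2)cc1OCc1ccccc1
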